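An easy step first: add two columns of a run and watch when their sum stops growing.

| setting | south-east | south | red | green | teal | blue |
|---|---|---|---|---|---|---|
| starting complex | 20 mM | 20 mM | 20 mM (in portions, 3, over 2.0 min) | 20 mM | 20 mM (fed, over 2.0 min) | 20 mM |
| incoming ligand | 1.3 equiv | 2.6 equiv | 1.30 equiv | 1.30 equiv (fed, over 2.0 min) | 1.30 equiv | 1.30 equiv |
| leaving ligand | 1 equiv | 1 equiv | 1.00 equiv | 1.00 equiv | 1.00 equiv | 1.00 equiv |
| remark | run made earlier | run made earlier | first portion at the start, last at 2.0 min | all else is in the flask from the start; the feed brings no volume worth counting | all else is in the flask from the start; the feed brings no volume worth counting | everything together at the start |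
| time |  |  | 3.0 min | 3.0 min | 3.0 min | 3.0 min |

south-east run (percent of the starting complex charged)

| time / min | side product / % | complex with two exchanged / % |
|---|---|---|
| 0.200 | 28.5 | 3.5 |
| 0.667 | 32.9 | 0.2 |
| 1.00 | 33.1 | 0 |
| 1.50 | 31.6 | 0 |
| 2.50 | 32.3 | 0.1 |
| 3.00 | 33.0 | 0.3 |

south run (percent of the starting complex charged)

| time / s | side product / % | complex with two exchanged / % |
|---|---|---|
| 10.0 | 36.6 | 10.8 |
| 15.0 | 45.1 | 4.8 |
| 20.0 | 48.9 | 0.5 |

(scatter of a reading: 1 percentage point)

- percentages count the starting complex that a species holds: one side product counts as two

* the flask that comes out highest in amount of side product, in percent of the starting complex charged; "all alike" if 1.5 percentage points covers them all (red / green / teal / blue / all alike)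
* amount of side product at the end, in percent of the starting complex charged, red
* amount of side product at the end, in percent of the starting complex charged, green
* amount of side product at the end, in percent of the starting complex charged, teal
* amount of side product at the end, in percent of the starting complex charged, blue

In the south-east run, side product plus complex with two exchanged comes to 32.0% at 0.200 min, close to the 33.1% of side product at 1.00 min, so call 0.200 min the working window. With twice the ligand, the south run's sum reads 49.9% at 15.0 s and 49.4% at 20.0 s, so the window stays near 0.25 min.

Yet if you count one ligand per complex held in side product, the south-east plateau has used a quarter of the ligand charge, while 66.9% of the complex is not in side product. I therefore take it that the incoming ligand is lost by a route of its own, on a clock that barely follows its charge.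

In teal, fed evenly over 2.0 min, 10.0% of the complex has arrived when the window closes; carry this as the dosed share, the part of the charged complex present while the ligand still works. Multiplying it by the plateau, I reckon about 3.31% for teal. Red, with a third of the complex in at the start, comes to about 11.0%, and blue, with the whole charge present, stays near 33.1%, which is more than either. Green is the mirror case: the complex stands in the flask from the start, but [incoming ligand] should hold about one window's feed, 2.60 mM, and I put no yield on that beyond expecting it below blue.

The forecast differs on red and teal: it names teal, with 33% for red, 3% for green, 33.5% for teal and 32.6% for blue, holding that “Dosing complex then follows the same ligand trajectory as batch”.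

The flasks give 8.62% in red, 18.3% in green, 0.998% in teal and 32.5% in blue, so blue stands highest.

    starting complex + incoming ligand ⇌ leaving ligand + complex with one exchanged (K = 1.10, k = 26.0 M⁻¹ s⁻¹)
    complex with one exchanged + incoming ligand ⇌ leaving ligand + complex with two exchanged (K = 1.70, k = 18.0 M⁻¹ s⁻¹)
    incoming ligand → decomposed reagent (k = 0.120 s⁻¹)
    starting complex + complex with two exchanged → side product (k = 15.0 M⁻¹ s⁻¹)

Teal lies below the dosed-share figure, as does red, and green's mean [incoming ligand] over the first 2.0 min was 1.38 mM, against my 2.60 mM. Teal and blue have come to rest: incoming ligand, the limiting reagent, stands at 0% of its charge in teal and 0% in blue at 3.00 min. At 30.0 min, ten times as long, teal reads 0.998%, and at the same 30.0 min blue reads 32.5%, so the extra time moves neither printed answer, and at 30.0 min teal keeps 99.0% of its starting complex.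

In the teal neighbour with 0.520 equiv of incoming ligand, the ligand's clock is taken as unchanged, so the dosed share remains 10.0%, and its product with the south-east plateau, 3.31%, is an estimate from a run with more ligand. That flask gives 0.246%, with 99.8% of the starting complex left.

The data were computed with made-up constants, noise included.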